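**Retrosynthetic overview**

1. The target is a chain of six benzene rings A–F joined by five diaryl ether oxygens. The last step is a twelvefold O-demethylation of a precursor in which only ring D carries free hydroxyls.
2. The strategy rests on ring D. Carbon D1, bonded to the ether oxygen of ring C, lies between the unsubstituted carbons D2 and D6; D3 and D5 carry OH; D4 carries the oxygen to ring E. D1 can therefore be the carbonyl carbon of an acetate ester of the hindered ring C phenol, D6 its methyl carbon, D3 and D5 carbinols, and D4 the α-carbon of an aryloxyacetate.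
3. Key disconnection: the D1=D2 bond, made by methylenation of an aryl hept-6-enoate and ring-closing metathesis of the aryl enol ether with the terminal alkene. Oxidation of the D3 and D5 carbinols then aromatises ring D without any elimination.
4. The heptenoate is cut at two aldol bonds (D5–D6 and D3–D4) into the A–B–C aryl acetate (two SNAr/Dakin cycles), the E–F aryloxyacetate (Ullmann coupling, Dakin oxidation, O-alkylation) and acrolein. The key step thus joins the two halves of the molecule at its centre.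
5. Ring order: rings A, B, C, E and F are bought as arenes. Ring D is the only ring formed (step 14) and is aromatised in step 16.

Key step: step 14

Remark on stereochemistry: the sp3 centres made in the two aldol steps are formed without control; these compounds are carried as racemic diastereomer mixtures, one stereoisomer is drawn, and all three centres become sp2 carbons of ring D on aromatisation.

Abbreviations: Ar(ABC) = 2,6-dimethoxy-4-[2,6-dimethoxy-4-(2,4,6-trimethoxyphenoxy)phenoxy]phenyl; Ar(EF) = 3,5-dimethoxy-4-(3,4,5-trimethoxyphenoxy)phenyl.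

**Route**

Step 1
Reactants: 1 2,4,6-trimethoxyphenol; 2 4-fluoro-2,6-dimethoxybenzaldehyde
Product: 3 2,6-dimethoxy-4-(2,4,6-trimethoxyphenoxy)benzaldehyde
Conditions: K2CO3, DMSO, 110 °C, Ar
Reagents that add atoms: none
Why: Nucleophilic aromatic substitution by addition–elimination, in which the hindered phenoxide attacks the unhindered fluorine-bearing carbon para to the formyl group that stabilises the Meisenheimer intermediate.

Step 2
Reactants: 3 2,6-dimethoxy-4-(2,4,6-trimethoxyphenoxy)benzaldehyde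
Product: 5 2,6-dimethoxy-4-(2,4,6-trimethoxyphenoxy)phenol, via aryl formate 4 (not isolated)
Conditions: mCPBA, CH2Cl2, 0 °C→rt; aq. Na2SO3/NaHCO3 wash; then K2CO3 (cat.), MeOH, rt
Reagents that add atoms: 3-chloroperoxybenzoic acid (mCPBA), OOC(=O)c1cccc(Cl)c1
Why: Dakin-type Baeyer–Villiger oxidation, in which the electron-rich 2,4,6-trioxygenated aryl group migrates to oxygen and mild methanolysis of the formate frees the 2,6-dimethoxyphenol once the peracid has been destroyed.

Step 3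
Reactants: 5 2,6-dimethoxy-4-(2,4,6-trimethoxyphenoxy)phenol; 2 4-fluoro-2,6-dimethoxybenzaldehyde
Product: 6 2,6-dimethoxy-4-[2,6-dimethoxy-4-(2,4,6-trimethoxyphenoxy)phenoxy]benzaldehyde
Conditions: K2CO3, DMSO, 110 °C, Ar
Reagents that add atoms: none
Why: Second nucleophilic aromatic substitution of the same kind, the new hindered phenoxide again reacting at the formyl-activated C–F carbon while the existing diaryl ether and methyl ethers are inert to carbonate.

Step 4
Reactants: 6 2,6-dimethoxy-4-[2,6-dimethoxy-4-(2,4,6-trimethoxyphenoxy)phenoxy]benzaldehyde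
Product: 8 Ar(ABC)–OH (the three-ring phenol), via aryl formate 7 (not isolated)
Conditions: mCPBA, CH2Cl2, 0 °C→rt; aq. Na2SO3/NaHCO3 wash; then K2CO3 (cat.), MeOH, rt
Reagents that add atoms: 3-chloroperoxybenzoic acid (mCPBA), OOC(=O)c1cccc(Cl)c1
Why: Dakin-type Baeyer–Villiger oxidation as in step 2, turning the formyl group of ring C into the hindered hydroxyl that will become the ring C–O–D1 oxygen.

Step 5
Reactants: 8 Ar(ABC)–OH; 9 acetyl chloride
Product: 10 Ar(ABC) acetate
Conditions: Et3N, DMAP (cat.), CH2Cl2, 0 °C→rt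
Reagents that add atoms: none
Why: DMAP-catalysed O-acylation, which makes the hindered aryl–O–D1 bond as a simple ester where no aryl–oxygen coupling is needed.

Step 6
Reactants: 11 3,4,5-trimethoxyphenol; 12 4-bromo-3,5-dimethoxybenzaldehyde
Product: 13 3,5-dimethoxy-4-(3,4,5-trimethoxyphenoxy)benzaldehyde
Conditions: CuI (10 mol%), picolinic acid (20 mol%), K3PO4, DMSO, 100 °C, Ar
Reagents that add atoms: none
Why: Ligand-accelerated Ullmann diaryl ether condensation, which should proceed because the phenol is unhindered and the di-ortho-substituted aryl bromide is activated by its para formyl group.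

Step 7
Reactants: 13 3,5-dimethoxy-4-(3,4,5-trimethoxyphenoxy)benzaldehyde
Product: 15 Ar(EF)–OH (3,5-dimethoxy-4-(3,4,5-trimethoxyphenoxy)phenol), via aryl formate 14 (not isolated)
Conditions: mCPBA, CH2Cl2, rt→40 °C; aq. Na2SO3/NaHCO3 wash; then K2CO3 (cat.), MeOH, rt
Reagents that add atoms: 3-chloroperoxybenzoic acid (mCPBA), OOC(=O)c1cccc(Cl)c1
Why: Baeyer–Villiger oxidation of a 4-aryloxybenzaldehyde with aryl migration, followed by formate methanolysis, giving the unhindered ring E phenol.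

Step 8
Reactants: 15 Ar(EF)–OH; 16 methyl bromoacetate
Product: 17 methyl 2-[Ar(EF)-oxy]acetate
Conditions: K2CO3, acetone, reflux
Reagents that add atoms: none
Why: Williamson ether synthesis (SN2 at the activated α-bromo ester), which forms the ring E–O–D4 bond at an sp3 carbon.

Step 9
Reactants: 17 methyl 2-[Ar(EF)-oxy]acetate; 18 acrolein
Product: 20 methyl 2-[Ar(EF)-oxy]-3-hydroxypent-4-enoate, via lithium enolate 19 (not isolated)
Conditions: LiN(i-Pr)2, THF, −78 °C; then acrolein, −78 °C; aq. NH4Cl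
Reagents that add atoms: none
Why: Aldol addition of a lithium ester enolate, which adds 1,2 to acrolein at −78 °C and forms the D3–D4 bond; the two new centres arise without control, which is acceptable because both end as sp2 carbons of ring D.

Step 10
Reactants: 20 methyl 2-[Ar(EF)-oxy]-3-hydroxypent-4-enoate
Product: 21 methyl 3-(tert-butyldimethylsilyloxy)-2-[Ar(EF)-oxy]pent-4-enoate
Conditions: TBSCl, imidazole, DMF, rt
Reagents that add atoms: tert-butyldimethylsilyl chloride, CC(C)(C)[Si](C)(C)Cl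
Why: Imidazole-promoted silylation of the secondary allylic alcohol, masking the D3 oxygen for the hydride, enolate and titanium steps.

Step 11
Reactants: 21 methyl 3-(tert-butyldimethylsilyloxy)-2-[Ar(EF)-oxy]pent-4-enoate
Product: 22 3-(tert-butyldimethylsilyloxy)-2-[Ar(EF)-oxy]pent-4-enal
Conditions: i-Bu2AlH, CH2Cl2, −78 °C; MeOH, then aq. potassium sodium tartrate
Reagents that add atoms: none
Why: Partial reduction of the ester with i-Bu2AlH, where the α-aryloxy oxygen should stabilise the tetrahedral aluminium hemiacetal at −78 °C so that the aldehyde appears only on work-up.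

Step 12
Reactants: 10 Ar(ABC) acetate; 22 3-(tert-butyldimethylsilyloxy)-2-[Ar(EF)-oxy]pent-4-enal
Product: 24 Ar(ABC) 5-(tert-butyldimethylsilyloxy)-4-[Ar(EF)-oxy]-3-hydroxyhept-6-enoate, via lithium enolate 23 (not isolated)
Conditions: LiN(i-Pr)2, THF, −78 °C (10 added to the base); then 22, −78 °C; aq. NH4Cl at −78 °C
Reagents that add atoms: none
Why: Aldol addition of the lithium enolate of a hindered aryl acetate, kept and quenched at −78 °C so that it neither fragments to ketene nor closes to a β-lactone; it forms the D5–D6 bond, and the new carbinol centre needs no control because it is oxidised in step 16.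

Step 13
Reactants: 24 Ar(ABC) 5-(tert-butyldimethylsilyloxy)-4-[Ar(EF)-oxy]-3-hydroxyhept-6-enoate
Product: 25 Ar(ABC) 3,5-bis(tert-butyldimethylsilyloxy)-4-[Ar(EF)-oxy]hept-6-enoate
Conditions: TBSOTf, 2,6-lutidine, CH2Cl2, −78→0 °C
Reagents that add atoms: tert-butyldimethylsilyl trifluoromethanesulfonate, CC(C)(C)[Si](C)(C)OS(=O)(=O)C(F)(F)F
Why: Silylation of the hindered β-hydroxyl with the silyl triflate and a non-nucleophilic base, leaving the ester as the only carbonyl and removing the free OH before the titanium and ruthenium reagents.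

Step 14
Reactants: 25 Ar(ABC) 3,5-bis(tert-butyldimethylsilyloxy)-4-[Ar(EF)-oxy]hept-6-enoate
Product: 27 1-[Ar(ABC)-oxy]-4-[Ar(EF)-oxy]-3,5-bis(tert-butyldimethylsilyloxy)cyclohex-1-ene, via aryl enol ether 26 (not isolated)
Conditions: Tebbe reagent Cp2Ti(μ-CH2)(μ-Cl)AlMe2 (2 equiv), pyridine (cat.), THF–toluene, −40 °C→rt; 0.1 M NaOH, filtration through basic Al2O3; then second-generation Grubbs catalyst RuCl2(=CHPh)(PCy3)(H2IMes) (10 mol%), toluene (0.005 M), 80 °C, Ar sparge
Reagents that add atoms: none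
Why: The titanium methylidene released from the Tebbe reagent adds across the ester C=O to an oxatitanacyclobutane that collapses to the aryl enol ether 26 and Cp2Ti=O; the ester is the only carbonyl in 25 and the reagent is non-basic, so the β-silyloxy group should not be eliminated. The ruthenium benzylidene then loads onto the monosubstituted terminal alkene, the new alkylidene adds intramolecularly to the 1,1-disubstituted enol ether, and cycloreversion of the ruthenacyclobutane expels ethylene and forms the D1=D2 bond. The closest known reaction type is the olefinic ester cyclisation (ester methylenation followed by enol ether–olefin ring-closing metathesis), and phenyl esters are known to undergo the methylenation. The six-membered carbocycle is closed by ring-closing metathesis with the new double bond endocyclic and the aryloxy group left exocyclic on D1. No stereocentre is formed and the three existing sp3 centres are not touched. The step needs initiation at the terminal alkene and cyclisation instead of cross-metathesis, which the hindered, electron-rich enol ether end, the six-membered ring size and high dilution should secure.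

Step 15
Reactants: 27 1-[Ar(ABC)-oxy]-4-[Ar(EF)-oxy]-3,5-bis(tert-butyldimethylsilyloxy)cyclohex-1-ene
Product: 28 5-[Ar(ABC)-oxy]-2-[Ar(EF)-oxy]cyclohex-4-ene-1,3-diol
Conditions: Bu4NF, THF, 0 °C→rt; aq. NH4Cl
Reagents that add atoms: none
Why: Fluoride-induced cleavage of both silyl ethers under basic, non-acidic conditions, chosen so that the aryl enol ether is not hydrolysed.

Step 16
Reactants: 28 5-[Ar(ABC)-oxy]-2-[Ar(EF)-oxy]cyclohex-4-ene-1,3-diol
Product: 30 5-[Ar(ABC)-oxy]-2-[Ar(EF)-oxy]benzene-1,3-diol, via cyclohexenedione 29 (not isolated)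
Conditions: Dess–Martin periodinane (2.2 equiv), NaHCO3, CH2Cl2, 0 °C→rt; aq. Na2S2O3/NaHCO3
Reagents that add atoms: none
Why: Dess–Martin oxidation of both secondary carbinols gives a 5-aryloxycyclohex-4-ene-1,3-dione, which is the keto tautomer of the resorcinol and should enolise to the arene at once; no leaving group is lost and the three sp3 centres are erased.

Step 17
Reactants: 30 5-[Ar(ABC)-oxy]-2-[Ar(EF)-oxy]benzene-1,3-diol
Product: 31 the target, the tetradecahydroxy hexaphenyl pentaether CNP0187343.0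
Conditions: BBr3 (excess), CH2Cl2, −78 °C→rt; MeOH at 0 °C, evaporation; degassed H2O, Ar
Reagents that add atoms: none
Why: Lewis acid-mediated cleavage of the twelve aryl methyl ethers (boron coordination, then bromide SN2 at methyl), to which diaryl ether bonds are inert, followed by hydrolysis of the aryl borates.

**Compound list**

1 | 2,4,6-trimethoxyphenol | COc1cc(OC)c(O)c(OC)c1 | starting material
2 | 4-fluoro-2,6-dimethoxybenzaldehyde | COc1cc(F)cc(OC)c1C=O | starting material
3 | 2,6-dimethoxy-4-(2,4,6-trimethoxyphenoxy)benzaldehyde | COc1cc(OC)c(Oc2cc(OC)c(C=O)c(OC)c2)c(OC)c1 | intermediate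
4 | 2,6-dimethoxy-4-(2,4,6-trimethoxyphenoxy)phenyl formate (not isolated) | COc1cc(OC)c(Oc2cc(OC)c(OC=O)c(OC)c2)c(OC)c1 | intermediate
5 | 2,6-dimethoxy-4-(2,4,6-trimethoxyphenoxy)phenol | COc1cc(OC)c(Oc2cc(OC)c(O)c(OC)c2)c(OC)c1 | intermediate
6 | 2,6-dimethoxy-4-[2,6-dimethoxy-4-(2,4,6-trimethoxyphenoxy)phenoxy]benzaldehyde | COc1cc(OC)c(Oc2cc(OC)c(Oc3cc(OC)c(C=O)c(OC)c3)c(OC)c2)c(OC)c1 | intermediate
7 | Ar(ABC) formate (not isolated) | COc1cc(OC)c(Oc2cc(OC)c(Oc3cc(OC)c(OC=O)c(OC)c3)c(OC)c2)c(OC)c1 | intermediate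
8 | Ar(ABC)–OH, 2,6-dimethoxy-4-[2,6-dimethoxy-4-(2,4,6-trimethoxyphenoxy)phenoxy]phenol | COc1cc(OC)c(Oc2cc(OC)c(Oc3cc(OC)c(O)c(OC)c3)c(OC)c2)c(OC)c1 | intermediate
9 | acetyl chloride | CC(Cl)=O | starting material
10 | Ar(ABC) acetate | CC(=O)Oc1c(OC)cc(Oc2c(OC)cc(Oc3c(OC)cc(OC)cc3OC)cc2OC)cc1OC | intermediate
11 | 3,4,5-trimethoxyphenol | COc1cc(O)cc(OC)c1OC | starting material
12 | 4-bromo-3,5-dimethoxybenzaldehyde | COc1cc(C=O)cc(OC)c1Br | starting material
13 | 3,5-dimethoxy-4-(3,4,5-trimethoxyphenoxy)benzaldehyde | COc1cc(C=O)cc(OC)c1Oc1cc(OC)c(OC)c(OC)c1 | intermediate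
14 | Ar(EF) formate (not isolated) | COc1cc(OC=O)cc(OC)c1Oc1cc(OC)c(OC)c(OC)c1 | intermediate
15 | Ar(EF)–OH, 3,5-dimethoxy-4-(3,4,5-trimethoxyphenoxy)phenol | COc1cc(O)cc(OC)c1Oc1cc(OC)c(OC)c(OC)c1 | intermediate
16 | methyl bromoacetate | COC(=O)CBr | starting material
17 | methyl 2-[3,5-dimethoxy-4-(3,4,5-trimethoxyphenoxy)phenoxy]acetate | COC(=O)COc1cc(OC)c(Oc2cc(OC)c(OC)c(OC)c2)c(OC)c1 | intermediate
18 | acrolein | C=CC=O | starting material
19 | lithium enolate of 17 (not isolated) | COC(=COc1cc(OC)c(Oc2cc(OC)c(OC)c(OC)c2)c(OC)c1)O[Li] | intermediate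
20 | methyl 2-[Ar(EF)-oxy]-3-hydroxypent-4-enoate (one stereoisomer drawn) | C=C[C@H](O)[C@@H](Oc1cc(OC)c(Oc2cc(OC)c(OC)c(OC)c2)c(OC)c1)C(=O)OC | intermediate
21 | methyl 3-(tert-butyldimethylsilyloxy)-2-[Ar(EF)-oxy]pent-4-enoate | C=C[C@H](O[Si](C)(C)C(C)(C)C)[C@@H](Oc1cc(OC)c(Oc2cc(OC)c(OC)c(OC)c2)c(OC)c1)C(=O)OC | intermediate
22 | 3-(tert-butyldimethylsilyloxy)-2-[Ar(EF)-oxy]pent-4-enal | C=C[C@H](O[Si](C)(C)C(C)(C)C)[C@@H](Oc1cc(OC)c(Oc2cc(OC)c(OC)c(OC)c2)c(OC)c1)C=O | intermediate
23 | lithium enolate of 10 (not isolated) | C=C(O[Li])Oc1c(OC)cc(Oc2c(OC)cc(Oc3c(OC)cc(OC)cc3OC)cc2OC)cc1OC | intermediate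
24 | Ar(ABC) 5-(tert-butyldimethylsilyloxy)-4-[Ar(EF)-oxy]-3-hydroxyhept-6-enoate | C=C[C@H](O[Si](C)(C)C(C)(C)C)[C@@H](Oc1cc(OC)c(Oc2cc(OC)c(OC)c(OC)c2)c(OC)c1)[C@H](O)CC(=O)Oc1c(OC)cc(Oc2c(OC)cc(Oc3c(OC)cc(OC)cc3OC)cc2OC)cc1OC | intermediate
25 | Ar(ABC) 3,5-bis(tert-butyldimethylsilyloxy)-4-[Ar(EF)-oxy]hept-6-enoate (key-step precursor) | C=C[C@H](O[Si](C)(C)C(C)(C)C)[C@@H](Oc1cc(OC)c(Oc2cc(OC)c(OC)c(OC)c2)c(OC)c1)[C@H](O[Si](C)(C)C(C)(C)C)CC(=O)Oc1c(OC)cc(Oc2c(OC)cc(Oc3c(OC)cc(OC)cc3OC)cc2OC)cc1OC | intermediate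
26 | 2-[Ar(ABC)-oxy]-4,6-bis(tert-butyldimethylsilyloxy)-5-[Ar(EF)-oxy]octa-1,7-diene (not isolated) | C=C[C@H](O[Si](C)(C)C(C)(C)C)[C@@H](Oc1cc(OC)c(Oc2cc(OC)c(OC)c(OC)c2)c(OC)c1)[C@H](O[Si](C)(C)C(C)(C)C)CC(=C)Oc1c(OC)cc(Oc2c(OC)cc(Oc3c(OC)cc(OC)cc3OC)cc2OC)cc1OC | intermediate
27 | 1-[Ar(ABC)-oxy]-4-[Ar(EF)-oxy]-3,5-bis(tert-butyldimethylsilyloxy)cyclohex-1-ene (key-step product) | C1=C(Oc2c(OC)cc(Oc3c(OC)cc(Oc4c(OC)cc(OC)cc4OC)cc3OC)cc2OC)C[C@@H](O[Si](C)(C)C(C)(C)C)[C@H](Oc2cc(OC)c(Oc3cc(OC)c(OC)c(OC)c3)c(OC)c2)[C@H]1O[Si](C)(C)C(C)(C)C | intermediate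
28 | 5-[Ar(ABC)-oxy]-2-[Ar(EF)-oxy]cyclohex-4-ene-1,3-diol | C1=C(Oc2c(OC)cc(Oc3c(OC)cc(Oc4c(OC)cc(OC)cc4OC)cc3OC)cc2OC)C[C@@H](O)[C@H](Oc2cc(OC)c(Oc3cc(OC)c(OC)c(OC)c3)c(OC)c2)[C@H]1O | intermediate
29 | 5-[Ar(ABC)-oxy]-2-[Ar(EF)-oxy]cyclohex-4-ene-1,3-dione (not isolated) | O=C1C=C(Oc2c(OC)cc(Oc3c(OC)cc(Oc4c(OC)cc(OC)cc4OC)cc3OC)cc2OC)CC(=O)C1Oc1cc(OC)c(Oc2cc(OC)c(OC)c(OC)c2)c(OC)c1 | intermediate
30 | 5-[Ar(ABC)-oxy]-2-[Ar(EF)-oxy]benzene-1,3-diol (hexamer dodecamethyl ether, ring D free) | COc1cc(OC)c(Oc2cc(OC)c(Oc3cc(OC)c(Oc4cc(O)c(Oc5cc(OC)c(Oc6cc(OC)c(OC)c(OC)c6)c(OC)c5)c(O)c4)c(OC)c3)c(OC)c2)c(OC)c1 | intermediate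
31 | CNP0187343.0 | Oc1cc(O)c(Oc2cc(O)c(Oc3cc(O)c(Oc4cc(O)c(Oc5cc(O)c(Oc6cc(O)c(O)c(O)c6)c(O)c5)c(O)c4)c(O)c3)c(O)c2)c(O)c1 | target

**Summary**

Total step count: 17. Longest linear sequence: 12 steps (steps 6–17, from 3,4,5-trimethoxyphenol); the A–B–C branch (steps 1–5) joins at step 12.

Steps most likely to fail:

1. Step 14. The methylenation may stall at the shielded aryl ester, or the ruthenium carbene may be diverted onto the electron-rich enol ether end so that intermolecular cross-metathesis at the terminal alkene outruns ring closure. The fallback gives up building ring D from a chain and adds the remaining rings one at a time by known SNAr/Dakin chemistry. It sets out from 8 and 2. Under the conditions of step 1 they should give the four-ring aldehyde F1. mCPBA then gives its aryl formate F2, and methanolysis the four-ring phenol F3. A second cycle with 2 gives the five-ring aldehyde F4, its formate F5 and the five-ring phenol F6. A third cycle gives the six-ring aldehyde F7, its formate F8 and the six-ring phenol F9, in which ring F carries a free 4-hydroxyl. BBr3 demethylation of F9 under the conditions of step 17 comes back to the route at 31.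

2. Step 16. The electron-rich resorcinol appears while periodinane is still present and may be oxidised further to quinone-type products, or a mono-oxidised β-hydroxy ketone may lose water. The fallback splits the oxidation into two chemoselective stages, setting out from 28. MnO2 in CH2Cl2 should oxidise only the allylic carbinol next to the enol ether double bond, giving the hydroxy enone F10 under neutral conditions. One equivalent of Dess–Martin periodinane, buffered with NaHCO3, then oxidises the remaining carbinol, so that no oxidant is left when the dione 29 tautomerises. The fallback comes back to the route at 30.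

3. Step 17. Cleavage of twelve methyl ethers may stop short, and the free tetradecaphenol may be degraded by air during isolation. The fallback isolates the product as a stable derivative, setting out from 30. After BBr3 treatment and methanol quench, the crude polyphenol is not isolated but acetylated (Ac2O, pyridine, DMAP) to the tetradecaacetate F11. F11 can be chromatographed away from partly methylated material, which is recycled through BBr3. Acid methanolysis of F11 (HCl in degassed MeOH, Ar) comes back to the route at 31.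

**Further compounds**

F1 | step 14 | four-ring aldehyde, Ar(ABC)-oxy-substituted 2,6-dimethoxybenzaldehyde | COc1cc(OC)c(Oc2cc(OC)c(Oc3cc(OC)c(Oc4cc(OC)c(C=O)c(OC)c4)c(OC)c3)c(OC)c2)c(OC)c1
F2 | step 14 | four-ring aryl formate | COc1cc(OC)c(Oc2cc(OC)c(Oc3cc(OC)c(Oc4cc(OC)c(OC=O)c(OC)c4)c(OC)c3)c(OC)c2)c(OC)c1
F3 | step 14 | four-ring phenol | COc1cc(OC)c(Oc2cc(OC)c(Oc3cc(OC)c(Oc4cc(OC)c(O)c(OC)c4)c(OC)c3)c(OC)c2)c(OC)c1
F4 | step 14 | five-ring aldehyde | COc1cc(OC)c(Oc2cc(OC)c(Oc3cc(OC)c(Oc4cc(OC)c(Oc5cc(OC)c(C=O)c(OC)c5)c(OC)c4)c(OC)c3)c(OC)c2)c(OC)c1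
F5 | step 14 | five-ring aryl formate | COc1cc(OC)c(Oc2cc(OC)c(Oc3cc(OC)c(Oc4cc(OC)c(Oc5cc(OC)c(OC=O)c(OC)c5)c(OC)c4)c(OC)c3)c(OC)c2)c(OC)c1
F6 | step 14 | five-ring phenol | COc1cc(OC)c(Oc2cc(OC)c(Oc3cc(OC)c(Oc4cc(OC)c(Oc5cc(OC)c(O)c(OC)c5)c(OC)c4)c(OC)c3)c(OC)c2)c(OC)c1
F7 | step 14 | six-ring aldehyde | COc1cc(OC)c(Oc2cc(OC)c(Oc3cc(OC)c(Oc4cc(OC)c(Oc5cc(OC)c(Oc6cc(OC)c(C=O)c(OC)c6)c(OC)c5)c(OC)c4)c(OC)c3)c(OC)c2)c(OC)c1
F8 | step 14 | six-ring aryl formate | COc1cc(OC)c(Oc2cc(OC)c(Oc3cc(OC)c(Oc4cc(OC)c(Oc5cc(OC)c(Oc6cc(OC)c(OC=O)c(OC)c6)c(OC)c5)c(OC)c4)c(OC)c3)c(OC)c2)c(OC)c1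
F9 | step 14 | six-ring phenol (tridecamethyl ether of the target, ring F 4-OH free) | COc1cc(OC)c(Oc2cc(OC)c(Oc3cc(OC)c(Oc4cc(OC)c(Oc5cc(OC)c(Oc6cc(OC)c(O)c(OC)c6)c(OC)c5)c(OC)c4)c(OC)c3)c(OC)c2)c(OC)c1
F10 | step 16 | 3-[Ar(ABC)-oxy]-6-[Ar(EF)-oxy]-5-hydroxycyclohex-2-en-1-one | C1=C(Oc2c(OC)cc(Oc3c(OC)cc(Oc4c(OC)cc(OC)cc4OC)cc3OC)cc2OC)C[C@@H](O)[C@H](Oc2cc(OC)c(Oc3cc(OC)c(OC)c(OC)c3)c(OC)c2)C1=O
F11 | step 17 | tetradecaacetate of the target | CC(=O)Oc1cc(OC(C)=O)c(Oc2cc(OC(C)=O)c(Oc3cc(OC(C)=O)c(Oc4cc(OC(C)=O)c(Oc5cc(OC(C)=O)c(Oc6cc(OC(C)=O)c(OC(C)=O)c(OC(C)=O)c6)c(OC(C)=O)c5)c(OC(C)=O)c4)c(OC(C)=O)c3)c(OC(C)=O)c2)c(OC(C)=O)c1
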